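The heptanoid chain is cut between C4 (the CH2 α to the C3 ketone) and C5 (the benzylic stereocentre on flavonol C8). The free C7–OH of ring A, ortho to C8, allows the unprotected 8-[(E)-3-arylprop-1-enyl]galangin to tautomerise under a chiral phosphoric acid to an ortho-quinone methide (C7=O, C8=C5). 3-Oxo-5-phenylpentanoic acid adds to C5 inside the chiral hydrogen-bonded complex and loses CO2, so a single protecting-group-free operation joins both halves, sets C5 and ends the synthesis. The precursor comes from C8-iodination of MOM-protected galangin, deprotection and Suzuki coupling with a eugenol-derived alkenylboronate.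

Key step: step 7

Assumption: the target is taken as the open-chain keto-phenol as drawn; a reversible cyclic hemiketal (O-7 onto the chain carbonyl) is regarded as the same compound and is opened on aqueous work-up.
Assumption: the sense of induction of the chiral acid must be confirmed by experiment; whichever catalyst enantiomer delivers the drawn C5 configuration is used.

Step 1
Reactants: 1 galangin
Product: 2 3,5,7-tris(methoxymethoxy)-2-phenyl-4H-chromen-4-one
Conditions: NaH (3.6 equiv), MOMCl (4 equiv), DMF, 0 °C → rt
Reagents that add atoms: chloromethyl methyl ether (MOMCl), COCCl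
Why: Williamson O-alkylation of the tris-sodium salt caps all three hydroxyls, the chelated 5-OH included, which is what later directs iodination to C8 instead of C6.

Step 2
Reactants: 2 3,5,7-tris(methoxymethoxy)-2-phenyl-4H-chromen-4-one
Product: 3 8-iodo-3,5,7-tris(methoxymethoxy)-2-phenyl-4H-chromen-4-one
Conditions: I2 (1.05 equiv), CF3CO2Ag (1.1 equiv), solid NaHCO3, CH2Cl2, 0 °C → rt, dark
Reagents that add atoms: iodine, II
Why: Electrophilic aromatic iodination by CF3CO2I formed in situ should go to C8 of a 5,7-dialkoxyflavone (C6 is flanked by two alkoxy groups and lacks the activation of a free 5-OH), while solid NaHCO3 takes up the acid so that the MOM acetals survive.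

Step 3
Reactants: 3 8-iodo-3,5,7-tris(methoxymethoxy)-2-phenyl-4H-chromen-4-one
Product: 4 8-iodogalangin (3,5,7-trihydroxy-8-iodo-2-phenyl-4H-chromen-4-one)
Conditions: 3 M HCl, MeOH/THF, 50 °C
Reagents that add atoms: none
Why: Acid-catalysed acetal exchange with methanol removes the three MOM groups as dimethoxymethane and leaves the aryl iodide untouched, and it is placed here because the acid-sensitive styrene installed next would not tolerate it.

Step 4
Reactants: 5 eugenol (4-allyl-2-methoxyphenol), 6 vinylboronic acid pinacol ester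
Product: 7 2-methoxy-4-[(E)-3-(4,4,5,5-tetramethyl-1,3,2-dioxaborolan-2-yl)prop-2-en-1-yl]phenol
Conditions: Grubbs II catalyst (3 mol%), 1,4-benzoquinone (10 mol%), 6 (2 equiv), CH2Cl2, 40 °C
Reagents that add atoms: none
Why: Olefin cross-metathesis between an allylarene and vinyl-Bpin should give the E-alkenylboronate under thermodynamic control, with ethylene loss as driving force and benzoquinone suppressing Ru–H double-bond migration.

Step 5
Reactants: 4 8-iodogalangin, 7 2-methoxy-4-[(E)-3-(4,4,5,5-tetramethyl-1,3,2-dioxaborolan-2-yl)prop-2-en-1-yl]phenol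
Product: 8 3,5,7-trihydroxy-8-[(E)-3-(4-hydroxy-3-methoxyphenyl)prop-1-en-1-yl]-2-phenyl-4H-chromen-4-one
Conditions: Pd(OAc)2 (5 mol%), SPhos (10 mol%), K3PO4 (5 equiv), degassed 1,4-dioxane/H2O (4:1), 70 °C
Reagents that add atoms: none
Why: Suzuki–Miyaura coupling of the aryl iodide with the alkenylboronate should proceed with retention of the E geometry, the electron-rich SPhos–Pd catalyst tolerating the phenoxides formed in aqueous base, while degassing protects the flavonol from base/O2 degradation.

Step 6
Reactants: 9 ethyl 3-oxo-5-phenylpentanoate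
Product: 10 3-oxo-5-phenylpentanoic acid
Conditions: 1 M aq NaOH, rt; then 1 M HCl, 0 °C, extraction, used at once
Reagents that add atoms: sodium hydroxide, [Na+].[OH-]
Why: Ester saponification followed by cold acidification gives the free β-keto acid, which is used immediately because it decarboxylates on standing.

Step 7
Reactants: 8 3,5,7-trihydroxy-8-[(E)-3-(4-hydroxy-3-methoxyphenyl)prop-1-en-1-yl]-2-phenyl-4H-chromen-4-one, 10 3-oxo-5-phenylpentanoic acid
Product: 13 3,5,7-trihydroxy-8-[(5R)-7-(4-hydroxy-3-methoxyphenyl)-3-oxo-1-phenylheptan-5-yl]-2-phenyl-4H-chromen-4-one (target), via ortho-quinone methide 11 (not isolated), via beta-keto acid adduct 12 (not isolated)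
Conditions: TRIP (10 mol%, enantiomer as required for the 5R product), 10 (3 equiv, in portions), ClCH2CH2Cl/EtOAc (5:1), 0.02 M, 40 °C
Reagents that add atoms: none
Why: The phosphoric acid shuttles the O7–H proton to the side-chain carbon C6 (tautomerisation of the o-hydroxystyrene), giving the ortho-quinone methide 11 hydrogen-bonded to the chiral phosphate; the enol of 10, held by the same phosphate, attacks the exocyclic carbon C5 with rearomatisation of ring A to give 12, which loses CO2 to leave the ketone. The closest known reaction types are the chiral Brønsted acid-catalysed conjugate addition of 1,3-dicarbonyl enols to in situ generated o-quinone methides and the organocatalytic enantioselective decarboxylative alkylation of β-keto acids with o-quinone methides. No ring is closed; ring A is dearomatised and rearomatised in passing. The single stereocentre C5 is controlled by the catalyst, whose 3,3'-aryl groups shield one face of the bound quinone methide so that the enol is delivered to the face that gives (R). The step needs protonation at C6 rather than C5, which the O-7/O-5/O-1 donors of ring A secure, and bonding through the carbon between the two carbonyls of 10, which the later-lost carboxyl group secures. It also needs intermolecular capture to outrun attack by the guaiacyl ring or by C6 of a second flavonol, which the excess of 10, high dilution and a weak acid that hydrogen-bonds rather than fully ionises the quinone methide should favour.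

Compound list
1 | galangin (3,5,7-trihydroxy-2-phenyl-4H-chromen-4-one) | O=c1c(O)c(-c2ccccc2)oc2cc(O)cc(O)c12 | starting material
2 | 3,5,7-tris(methoxymethoxy)-2-phenyl-4H-chromen-4-one | COCOc1cc(OCOC)c2c(c1)oc(-c1ccccc1)c(OCOC)c2=O | intermediate
3 | 8-iodo-3,5,7-tris(methoxymethoxy)-2-phenyl-4H-chromen-4-one | COCOc1cc(OCOC)c2c(c1I)oc(-c1ccccc1)c(OCOC)c2=O | intermediate
4 | 8-iodogalangin (3,5,7-trihydroxy-8-iodo-2-phenyl-4H-chromen-4-one) | O=c1c(O)c(-c2ccccc2)oc2c(I)c(O)cc(O)c12 | intermediate
5 | eugenol (4-allyl-2-methoxyphenol) | COc1cc(CC=C)ccc1O | starting material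
6 | vinylboronic acid pinacol ester (2-ethenyl-4,4,5,5-tetramethyl-1,3,2-dioxaborolane) | C=CB1OC(C)(C)C(C)(C)O1 | starting material
7 | 2-methoxy-4-[(E)-3-(4,4,5,5-tetramethyl-1,3,2-dioxaborolan-2-yl)prop-2-en-1-yl]phenol | COc1cc(C/C=C/B2OC(C)(C)C(C)(C)O2)ccc1O | intermediate
8 | 3,5,7-trihydroxy-8-[(E)-3-(4-hydroxy-3-methoxyphenyl)prop-1-en-1-yl]-2-phenyl-4H-chromen-4-one | COc1cc(C/C=C/c2c(O)cc(O)c3c(=O)c(O)c(-c4ccccc4)oc23)ccc1O | intermediate
9 | ethyl 3-oxo-5-phenylpentanoate | CCOC(=O)CC(=O)CCc1ccccc1 | starting material
10 | 3-oxo-5-phenylpentanoic acid | OC(=O)CC(=O)CCc1ccccc1 | intermediate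
11 | ortho-quinone methide of 8: 3,5-dihydroxy-8-[3-(4-hydroxy-3-methoxyphenyl)propylidene]-2-phenyl-8H-chromene-4,7-dione (not isolated) | O=C1C=C(O)C2=C(OC(c3ccccc3)=C(O)C2=O)C1=CCCc1ccc(O)c(OC)c1 | intermediate
12 | β-keto acid adduct: 2-[(1R)-3-(4-hydroxy-3-methoxyphenyl)-1-(3,5,7-trihydroxy-4-oxo-2-phenyl-4H-chromen-8-yl)propyl]-3-oxo-5-phenylpentanoic acid, α-carbon unassigned (not isolated) | COc1cc(CC[C@H](C(C(=O)O)C(=O)CCc2ccccc2)c2c(O)cc(O)c3c(=O)c(O)c(-c4ccccc4)oc23)ccc1O | intermediate
13 | 3,5,7-trihydroxy-8-[(5R)-7-(4-hydroxy-3-methoxyphenyl)-3-oxo-1-phenylheptan-5-yl]-2-phenyl-4H-chromen-4-one (CNP0164153.1) | COc1cc(CC[C@H](CC(=O)CCc2ccccc2)c2c(O)cc(O)c3c(=O)c(O)c(-c4ccccc4)oc23)ccc1O | target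

Total step count: 7. Longest linear sequence: 5 steps (1 → 2 → 3 → 4 → 8 → 13; steps 1, 2, 3, 5, 7).

Steps most likely to fail

Step 7. The weak chiral acid may generate the quinone methide too slowly from the carbonyl-deactivated styrene. Facial discrimination may be poor at an alkyl-substituted quinone methide. The guaiacyl ring may close onto C5 in an intramolecular Friedel–Crafts reaction, or the material may oligomerise through C6 of a second flavonol. The fallback sets out from 8 and returns at 13, and replaces the acid-generated cation-like species by a base-generated neutral quinone methide under hydrogen-bonding catalysis. Compound 8 is treated with p-toluenesulfinic acid (CH2Cl2, rt), which should add across the styrene at the benzylic carbon to give the racemic sulfone 3,5,7-trihydroxy-8-[3-(4-hydroxy-3-methoxyphenyl)-1-(4-methylbenzenesulfonyl)propyl]-2-phenyl-4H-chromen-4-one F1. F1 and 10 are then combined with a quinine-derived bifunctional squaramide (10 mol%) and aqueous NaHCO3 in CH2Cl2/EtOAc at rt. Base-induced loss of sulfinate releases 11, and the known squaramide-catalysed enantioselective decarboxylative addition of the β-keto acid (through 12) should give 13.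

Step 5. The poly-phenoxide of 4 may slow oxidative addition or bind palladium, protodeiodination may compete, and the flavonol may degrade in hot aqueous base. The fallback sets out from 4 and returns at 8, masking the phenols as base-labile esters for the coupling. Compound 4 is peracetylated (Ac2O, pyridine, rt) to 8-iodo-4-oxo-2-phenyl-4H-chromene-3,5,7-triyl triacetate F2. Anhydrous Suzuki–Miyaura coupling of F2 with 7 (Pd2(dba)3, P(t-Bu)3·HBF4, KF, THF, 50 °C) should give 8-[(E)-3-(4-hydroxy-3-methoxyphenyl)prop-1-en-1-yl]-4-oxo-2-phenyl-4H-chromene-3,5,7-triyl triacetate F3. Methanolysis (K2CO3, MeOH, rt) then removes the acetates without any acid and delivers 8.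

Step 2. Iodination may leak to C6 or to double iodination, and liberated acid may strip MOM groups and so change the directing pattern. The fallback sets out from 1 and returns at 8, using a sigmatropic shift from O-7 to fix the C8 regiochemistry instead of electrophilic substitution. Galangin 1 is mono-allylated at its most acidic 7-OH (allyl bromide 1.05 equiv, K2CO3, acetone, rt) to 7-(allyloxy)-3,5-dihydroxy-2-phenyl-4H-chromen-4-one F4. Aromatic Claisen rearrangement (N,N-diethylaniline, 190 °C) should move the allyl group to C8 and give 8-allyl-3,5,7-trihydroxy-2-phenyl-4H-chromen-4-one F5. Ru–H isomerisation (RuHCl(CO)(PPh3)3, toluene, 80 °C) gives 3,5,7-trihydroxy-2-phenyl-8-[(E)-prop-1-en-1-yl]-4H-chromen-4-one F6. Cross-metathesis of F6 with eugenol 5 (Hoveyda–Grubbs II, CH2Cl2, 40 °C) then gives 8 with loss of propene.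

Further compounds
F1 | step 7 | 3,5,7-trihydroxy-8-[3-(4-hydroxy-3-methoxyphenyl)-1-(4-methylbenzenesulfonyl)propyl]-2-phenyl-4H-chromen-4-one (racemic) | COc1cc(CCC(c2c(O)cc(O)c3c(=O)c(O)c(-c4ccccc4)oc23)S(=O)(=O)c2ccc(C)cc2)ccc1O
F2 | step 5 | 8-iodo-4-oxo-2-phenyl-4H-chromene-3,5,7-triyl triacetate | CC(=O)Oc1cc(OC(C)=O)c2c(c1I)oc(-c1ccccc1)c(OC(C)=O)c2=O
F3 | step 5 | 8-[(E)-3-(4-hydroxy-3-methoxyphenyl)prop-1-en-1-yl]-4-oxo-2-phenyl-4H-chromene-3,5,7-triyl triacetate | COc1cc(C/C=C/c2c(OC(C)=O)cc(OC(C)=O)c3c(=O)c(OC(C)=O)c(-c4ccccc4)oc23)ccc1O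
F4 | step 2 | 7-(allyloxy)-3,5-dihydroxy-2-phenyl-4H-chromen-4-one | C=CCOc1cc(O)c2c(c1)oc(-c1ccccc1)c(O)c2=O
F5 | step 2 | 8-allyl-3,5,7-trihydroxy-2-phenyl-4H-chromen-4-one | C=CCc1c(O)cc(O)c2c1oc(-c1ccccc1)c(O)c2=O
F6 | step 2 | 3,5,7-trihydroxy-2-phenyl-8-[(E)-prop-1-en-1-yl]-4H-chromen-4-one | C/C=C/c1c(O)cc(O)c2c1oc(-c1ccccc1)c(O)c2=O
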